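**Retrosynthetic overview**

- The target comes from a Claisen–Schmidt condensation and acid release, joining a peroxyketal-protected acetophenone (ring A) with THP-protected 4-hydroxybenzaldehyde (ring B).
- The C6''–OOH bond is made by cathodic reduction of O2 and SN2 displacement of an (S)-mesylate with inversion; the (S) centre is bought in (S)-5-oxotetrahydrofuran-2-carboxylic acid (from L-glutamic acid).
- The Ar–CH2 bond and the (E)-C2''=C3'' olefin come from Negishi carboalumination of an (S)-enynol and Pd coupling with a benzylic bromide made from 2,4-dihydroxy-3-methylacetophenone, whose methyl group fixes the ring position.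
- The enynol comes from the lactone acid: CO2H to acetyl to isopropenyl, then lactone to lactol to terminal alkyne.
- No ring is formed: ring A and ring B are bought, and the lactone ring of the chiral acid is opened in step 3.

Assumption: 1, 7 and 17 are catalogue compounds, and 1 is bought as the (S)-enantiomer.

**Route**

Step 1
Reactants: 1 (S)-5-oxotetrahydrofuran-2-carboxylic acid
Product: 3 (S)-5-acetyldihydrofuran-2(3H)-one, via acid chloride 2 (not isolated)
Conditions: (COCl)2, DMF (cat.), CH2Cl2, 0 °C to rt; concentrate; Me2CuLi (from MeLi, CuI), Et2O, −78 °C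
Reagents that add atoms: oxalyl chloride O=C(Cl)C(=O)Cl (the Cl of 2); lithium dimethylcuprate [Li+].C[Cu-]C (the CH3 of 3)
Why: Acyl chloride formation followed by Gilman ketone synthesis, in which the cuprate reacts with the acid chloride at −78 °C much faster than with the lactone or the product ketone, and the bought (S) centre is not enolised.

Step 2
Reactants: 3 (S)-5-acetyldihydrofuran-2(3H)-one
Product: 4 (S)-5-(prop-1-en-2-yl)dihydrofuran-2(3H)-one
Conditions: Zn, CH2Br2, TiCl4 (pre-aged reagent), THF/CH2Cl2, 0 °C to rt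
Reagents that add atoms: dibromomethane BrCBr
Why: Takai–Lombardo methylenation uses a non-basic titanium–zinc methylene reagent that converts the ketone but not the lactone and does not enolise the α-acyloxy ketone, so the (S) centre is kept.

Step 3
Reactants: 4 (S)-5-(prop-1-en-2-yl)dihydrofuran-2(3H)-one
Product: 6 (S)-2-methylhept-1-en-6-yn-3-ol, via lactol 5 (not isolated)
Conditions: i-Bu2AlH, CH2Cl2, −78 °C; then MeOH, K2CO3, dimethyl (1-diazo-2-oxopropyl)phosphonate, −78 °C to rt
Reagents that add atoms: dimethyl (1-diazo-2-oxopropyl)phosphonate COP(=O)(OC)C(=[N+]=[N-])C(C)=O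
Why: Partial reduction of the γ-lactone to the lactol is followed in the same pot by Seyferth–Gilbert homologation with the Ohira–Bestmann reagent on the open hydroxy-aldehyde form, and the stereocentre, two carbons away from the aldehyde, is untouched.

Step 4
Reactants: 7 1-(2,4-dihydroxy-3-methylphenyl)ethanone
Product: 8 1-(2-hydroxy-4-methoxy-3-methylphenyl)ethanone
Conditions: MeI (1.1 equiv), K2CO3, acetone, rt
Reagents that add atoms: iodomethane CI
Why: Williamson ether synthesis is selective for the 4-OH because the 2-OH is held in a hydrogen bond to the acetyl group and is far less nucleophilic.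

Step 5
Reactants: 8 1-(2-hydroxy-4-methoxy-3-methylphenyl)ethanone
Product: 9 6-acetyl-3-methoxy-2-methylphenyl acetate
Conditions: Ac2O, DMAP (cat.), pyridine, 50 °C
Reagents that add atoms: acetic anhydride CC(=O)OC(C)=O
Why: DMAP-catalysed acylation caps the chelated phenol so that the ring is less prone to ionic bromination and no phenolic O–H can quench the radical chain of the next step.

Step 6
Reactants: 9 6-acetyl-3-methoxy-2-methylphenyl acetate
Product: 10 6-acetyl-2-(bromomethyl)-3-methoxyphenyl acetate
Conditions: NBS, AIBN (cat.), PhCF3, 85 °C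
Reagents that add atoms: N-bromosuccinimide O=C1CCC(=O)N1Br
Why: Wohl–Ziegler bromination in a non-polar solvent under radical initiation attacks the only benzylic methyl group (the acetyl CH3 is polarity-mismatched for bromine atoms), which fixes the side-chain attachment carbon on ring A without any regiochemical question.

Step 7
Reactants: 6 (S)-2-methylhept-1-en-6-yn-3-ol; 10 6-acetyl-2-(bromomethyl)-3-methoxyphenyl acetate
Product: 13 1-{2-hydroxy-3-[(2E,6S)-6-hydroxy-3,7-dimethylocta-2,7-dien-1-yl]-4-methoxyphenyl}ethanone, via alkenylalane 11 (not isolated), via acetate 12 (not isolated)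
Conditions: Me3Al (3 equiv), Cp2ZrCl2 (0.25 equiv), CH2Cl2, 0 °C to rt; evaporate volatiles; 10, Pd(PPh3)4 (5 mol%), THF, 0 °C to rt; then MeOH, K2CO3, rt
Reagents that add atoms: trimethylaluminium C[Al](C)C
Why: Zirconium-catalysed Negishi carboalumination adds methyl and aluminium syn across the terminal alkyne (methyl to the internal carbon) to give the (E)-alkenylalane, which is cross-coupled with the benzylic bromide under palladium catalysis with retention of olefin geometry while the alcohol rides as its aluminium alkoxide and the isopropenyl group stays inert, and methanolic K2CO3 then removes the aryl acetate.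

Step 8
Reactants: 13 1-{2-hydroxy-3-[(2E,6S)-6-hydroxy-3,7-dimethylocta-2,7-dien-1-yl]-4-methoxyphenyl}ethanone
Product: 14 (3S,6E)-8-(3-acetyl-2-hydroxy-6-methoxyphenyl)-2,6-dimethylocta-1,6-dien-3-yl methanesulfonate
Conditions: MsCl (1.05 equiv), Et3N, CH2Cl2, −40 °C, 20 min; cold work-up, used at once
Reagents that add atoms: methanesulfonyl chloride CS(=O)(=O)Cl
Why: Sulfonylation through sulfene is fast for the secondary alcohol at −40 °C and leaves the hindered, hydrogen-bonded phenol alone, and since the C–O bond is not broken the (S) configuration is retained.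

Step 9
Reactants: 14 (3S,6E)-8-(3-acetyl-2-hydroxy-6-methoxyphenyl)-2,6-dimethylocta-1,6-dien-3-yl methanesulfonate
Product: 15 1-{2-hydroxy-3-[(2E,6R)-6-hydroperoxy-3,7-dimethylocta-2,7-dien-1-yl]-4-methoxyphenyl}ethanone
Conditions: O2 (1 atm), Bu4NBF4 (0.1 M), DMF, divided cell, carbon-felt cathode held at −1.0 V versus Ag/AgCl, Mg anode, 0 °C, 14 added slowly to the catholyte, about 3.5 F/mol; then cold aq. NaH2PO4
Reagents that add atoms: dioxygen O=O
Why: Proposed new method: cathodic one-electron reduction of O2 in dry DMF gives a pool of tetrabutylammonium superoxide, which displaces the allylic mesylate of 14 by SN2 with inversion ((S) to (R)) to give an allylperoxyl radical that a second superoxide (or the cathode) reduces to the peroxide anion, protonated on buffer work-up, so that both oxygen atoms of the OOH group come from O2 and the bought configuration is transferred, not created; slow addition of 14 into excess superoxide at 0 °C keeps the product anion from alkylating a second molecule of 14 and outruns E2 and SN2′, the hydroperoxide anion formed from the phenolic proton gives the same product by the same pathway, and the closest known reactions are the displacement of secondary sulfonates and halides by KO2/18-crown-6 with inversion and the alkylation of basic H2O2 by secondary mesylates, neither of which has been run electrochemically on a secondary allylic sulfonate to give an isolated enantioenriched allylic hydroperoxide.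

Step 10
Reactants: 15 1-{2-hydroxy-3-[(2E,6R)-6-hydroperoxy-3,7-dimethylocta-2,7-dien-1-yl]-4-methoxyphenyl}ethanone
Product: 16 1-{2-hydroxy-4-methoxy-3-[(2E,6R)-6-[(2-methoxypropan-2-yl)peroxy]-3,7-dimethylocta-2,7-dien-1-yl]phenyl}ethanone
Conditions: 2-methoxypropene, PPTS (cat.), CH2Cl2, 0 °C
Reagents that add atoms: 2-methoxypropene C=C(C)OC
Why: Acid-catalysed addition of the hydroperoxide O–H to the enol ether (peroxyketal formation) masks the OOH group as a base-stable peroxide that cannot epoxidise the enone made in the next step, and the stereocentre is not involved.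

Step 11
Reactants: 16 1-{2-hydroxy-4-methoxy-3-[(2E,6R)-6-[(2-methoxypropan-2-yl)peroxy]-3,7-dimethylocta-2,7-dien-1-yl]phenyl}ethanone; 17 4-(tetrahydro-2H-pyran-2-yloxy)benzaldehyde
Product: 19 (E)-1-{2-hydroxy-3-[(2E,6R)-6-hydroperoxy-3,7-dimethylocta-2,7-dien-1-yl]-4-methoxyphenyl}-3-(4-hydroxyphenyl)prop-2-en-1-one, via protected chalcone 18 (not isolated)
Conditions: Ba(OH)2·8H2O (1.5 equiv), MeOH, 35 °C; then HCl in MeOH to pH 2, 0 °C to rt
Reagents that add atoms: none
Why: Claisen–Schmidt aldol condensation gives the (E)-enone by E1cB dehydration while the peroxyketal tolerates the base, and mild methanolic acid then cleaves the peroxyketal and the THP acetal in the same pot without touching the (R) centre.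

**Compound list**

1 | (S)-5-oxotetrahydrofuran-2-carboxylic acid | O=C(O)[C@@H]1CCC(=O)O1 | starting material
2 | (S)-5-oxotetrahydrofuran-2-carbonyl chloride | O=C(Cl)[C@@H]1CCC(=O)O1 | intermediate
3 | (S)-5-acetyldihydrofuran-2(3H)-one | CC(=O)[C@@H]1CCC(=O)O1 | intermediate
4 | (S)-5-(prop-1-en-2-yl)dihydrofuran-2(3H)-one | C=C(C)[C@@H]1CCC(=O)O1 | intermediate
5 | (5S)-5-(prop-1-en-2-yl)tetrahydrofuran-2-ol (lactol, both anomers) | C=C(C)[C@@H]1CCC(O)O1 | intermediate
6 | (S)-2-methylhept-1-en-6-yn-3-ol | C=C(C)[C@H](CCC#C)O | intermediate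
7 | 1-(2,4-dihydroxy-3-methylphenyl)ethanone | CC(=O)c1ccc(O)c(C)c1O | starting material
8 | 1-(2-hydroxy-4-methoxy-3-methylphenyl)ethanone | COc1ccc(C(C)=O)c(O)c1C | intermediate
9 | 6-acetyl-3-methoxy-2-methylphenyl acetate | COc1ccc(C(C)=O)c(OC(C)=O)c1C | intermediate
10 | 6-acetyl-2-(bromomethyl)-3-methoxyphenyl acetate | COc1ccc(C(C)=O)c(OC(C)=O)c1CBr | intermediate
11 | dimethyl[(1E,5S)-5-[(dimethylalumanyl)oxy]-2,6-dimethylhepta-1,6-dien-1-yl]alumane | C=C(C)[C@H](CC/C(C)=C/[Al](C)C)O[Al](C)C | intermediate
12 | 6-acetyl-2-[(2E,6S)-6-hydroxy-3,7-dimethylocta-2,7-dien-1-yl]-3-methoxyphenyl acetate (in the flask as its aluminium alkoxide) | C=C(C)[C@H](CC/C(C)=C/Cc1c(OC)ccc(C(C)=O)c1OC(C)=O)O | intermediate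
13 | 1-{2-hydroxy-3-[(2E,6S)-6-hydroxy-3,7-dimethylocta-2,7-dien-1-yl]-4-methoxyphenyl}ethanone | C=C(C)[C@H](CC/C(C)=C/Cc1c(OC)ccc(C(C)=O)c1O)O | intermediate
14 | (3S,6E)-8-(3-acetyl-2-hydroxy-6-methoxyphenyl)-2,6-dimethylocta-1,6-dien-3-yl methanesulfonate | C=C(C)[C@H](CC/C(C)=C/Cc1c(OC)ccc(C(C)=O)c1O)OS(C)(=O)=O | intermediate
15 | 1-{2-hydroxy-3-[(2E,6R)-6-hydroperoxy-3,7-dimethylocta-2,7-dien-1-yl]-4-methoxyphenyl}ethanone | C=C(C)[C@@H](CC/C(C)=C/Cc1c(OC)ccc(C(C)=O)c1O)OO | intermediate
16 | 1-{2-hydroxy-4-methoxy-3-[(2E,6R)-6-[(2-methoxypropan-2-yl)peroxy]-3,7-dimethylocta-2,7-dien-1-yl]phenyl}ethanone | C=C(C)[C@@H](CC/C(C)=C/Cc1c(OC)ccc(C(C)=O)c1O)OOC(C)(C)OC | intermediate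
17 | 4-(tetrahydro-2H-pyran-2-yloxy)benzaldehyde (racemic acetal) | O=Cc1ccc(OC2CCCCO2)cc1 | starting material
18 | (E)-1-{2-hydroxy-4-methoxy-3-[(2E,6R)-6-[(2-methoxypropan-2-yl)peroxy]-3,7-dimethylocta-2,7-dien-1-yl]phenyl}-3-[4-(tetrahydro-2H-pyran-2-yloxy)phenyl]prop-2-en-1-one (both epimers at the acetal carbon) | C=C(C)[C@@H](CC/C(C)=C/Cc1c(OC)ccc(C(=O)/C=C/c2ccc(OC3CCCCO3)cc2)c1O)OOC(C)(C)OC | intermediate
19 | (E)-1-{2-hydroxy-3-[(2E,6R)-6-hydroperoxy-3,7-dimethylocta-2,7-dien-1-yl]-4-methoxyphenyl}-3-(4-hydroxyphenyl)prop-2-en-1-one | C=C(C)[C@@H](CC/C(C)=C/Cc1c(OC)ccc(C(=O)/C=C/c2ccc(O)cc2)c1O)OO | target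

**Step count and risks**

Total step count: 11. Longest linear sequence: 8 (steps 1, 2, 3, 7, 8, 9, 10, 11).

The three steps most likely to fail:

Step 7 (carboalumination and coupling). Residual methylaluminium species may add to the aryl ketone or cleave the aryl acetate of 10 before the palladium coupling is complete. The fallback reverses the polarity of the coupling. It sets out from 6: the same carboalumination (11) is quenched with I2 and the alkenyl iodide (3S,6E)-7-iodo-2,6-dimethylhepta-1,6-dien-3-ol F1 is isolated. Separately 10 is treated with zinc dust and LiCl in THF to give the ketone-tolerant benzylic reagent [(2-acetoxy-3-acetyl-6-methoxyphenyl)methyl]zinc bromide F2. Negishi coupling of F1 with F2 (Pd(OAc)2, SPhos, THF, rt) gives 12, where the route is rejoined; K2CO3 in MeOH as in step 7 then gives 13.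

Step 9 (the proposed electrochemical hydroperoxidation). Superoxide or the hydroperoxide anion may attack the hydroxyaryl ketone (Dakin-type cleavage), the peroxide anion may alkylate a second mesylate, or E2 and SN2′ may compete. The fallback is known chemistry. It sets out from 14 and alkylates the caesium salt of 2-methoxyprop-2-yl hydroperoxide (CsOH·H2O, DMF, 0 °C) by SN2 with inversion. This gives the peroxyketal directly, so the route is rejoined at 16 and step 10 is no longer needed; this fallback makes no new compound (F0).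

Step 11 (condensation in base). Prolonged exposure to Ba(OH)2 may trigger Kornblum–DeLaMare fragmentation of the secondary allylic peroxyketal. The fallback replaces the equilibrating condensation by a directed aldol. It sets out from 16: LiN(SiMe3)2 (2.2 equiv), THF, −78 °C gives the phenoxide-enolate, which adds to 17 to give the β-hydroxy ketone 3-hydroxy-1-{2-hydroxy-4-methoxy-3-[(2E,6R)-6-[(2-methoxypropan-2-yl)peroxy]-3,7-dimethylocta-2,7-dien-1-yl]phenyl}-3-[4-(tetrahydro-2H-pyran-2-yloxy)phenyl]propan-1-one F3. Methanolic HCl (pH 2, rt) then dehydrates the electron-rich benzylic carbinol to the (E)-enone and cleaves both acetals, so the route is rejoined at 19.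

**Further compounds**

F1 | step 7 | (3S,6E)-7-iodo-2,6-dimethylhepta-1,6-dien-3-ol | C=C(C)[C@H](CC/C(C)=C/I)O
F2 | step 7 | [(2-acetoxy-3-acetyl-6-methoxyphenyl)methyl]zinc bromide | COc1ccc(C(C)=O)c(OC(C)=O)c1C[Zn]Br
F0 | step 9 | none | none
F3 | step 11 | 3-hydroxy-1-{2-hydroxy-4-methoxy-3-[(2E,6R)-6-[(2-methoxypropan-2-yl)peroxy]-3,7-dimethylocta-2,7-dien-1-yl]phenyl}-3-[4-(tetrahydro-2H-pyran-2-yloxy)phenyl]propan-1-one (mixture at the carbinol and acetal carbons) | C=C(C)[C@@H](CC/C(C)=C/Cc1c(OC)ccc(C(=O)CC(O)c2ccc(OC3CCCCO3)cc2)c1O)OOC(C)(C)OC
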